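A direct plan would build ring C by the chalcone route.
O-Benzylsyringaldehyde would be brominated and then methoxylated (NaOMe, CuBr) to 4-(benzyloxy)-2,3,5-trimethoxybenzaldehyde A1, and phloroacetophenone would be dibenzylated to A2.
Claisen–Schmidt condensation would give chalcone A3, I2/DMSO at 130 °C would close and dehydrogenate it to tri-O-benzyl flavone A4, and hydrogenolysis would free the three phenols.
Weak point 1: putting on and taking off three benzyl ethers builds nothing; the selective dibenzylation of phloroacetophenone competes with C-benzylation and over-alkylation, and the final hydrogenolysis puts the C2=C3 bond of the finished flavone at risk.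
Weak point 2: the bromination/copper methoxylation pair is a two-step run-up that installs a single methoxy group on the B ring.
Weak point 3: the oxidative cyclisation produces HI at 130 °C beside three benzyl ethers and an electron-rich ring A (loss of the 5-O-benzyl group, ring iodination), and it passes through a flavanone stereocentre that is made only to be destroyed.

**Retrosynthetic overview**
Ring C is closed last, in one protecting-group-free operation: thermal union of phloroglucinol (ring A, bought whole) with the B-ring aroylacetate 12 forms C4–C4a by C-acylation through an aroylketene and then O1–C2 by cyclodehydration.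
The feature used is the 5,7-dihydroxy ring A: its parent phenol is threefold symmetric, so the annulation needs neither regiocontrol nor protection, and the two hydroxyls left over are the 5-OH and 7-OH of the target.
The B ring comes from 1,2,4-trimethoxybenzene: lithiation between two methoxy groups and oxidation install the one free hydroxyl (the later 4'-OH) already distinct from the three methyl ethers, and this hydroxyl directs the C1' carbon para to itself.
No benzyl ether, no copper methoxylation, no oxidative dehydrogenation and no hydrogenation appear, and no stereocentre is made in passing.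

Key step: step 4

Remark: the target has no stereocentre; commercial phloroglucinol dihydrate is assumed to be dried (110 °C, vacuum) before step 4, since water would hydrolyse the ketene.

Step 1
Reactants: 1 1,2,4-trimethoxybenzene; 2 n-butyllithium; 3 trimethyl borate; 4 hydrogen peroxide
Product: 7 2,3,6-trimethoxyphenol, via aryllithium 5 (not isolated), via arylboronate 6 (not isolated)
Conditions: n-BuLi (1.1 equiv), THF, 0 °C to rt; B(OMe)3 (1.5 equiv), −78 °C to rt; AcOH (1.5 equiv), 30% aq. H2O2 (2 equiv), 0 °C to rt
Reagents that add atoms: hydrogen peroxide (4), OO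
Why: Directed ortho-metalation should take place at C3, the position flanked by two methoxy groups, and borylation followed by the peroxide-induced 1,2-shift of the aryl group from boron to oxygen turns the C–Li bond into C–OH; no stereocentre.

Step 2
Reactants: 7 2,3,6-trimethoxyphenol; 8 hexamethylenetetramine; 9 water
Product: 10 4-hydroxy-2,3,5-trimethoxybenzaldehyde
Conditions: (CH2)6N4 (2 equiv), CF3CO2H, 85 °C, N2; then 3 M aq. HCl, 60 °C
Reagents that add atoms: hexamethylenetetramine (8), C1N2CN3CN1CN(C2)C3; water (9), O
Why: Duff formylation, in which the iminium ion from protonated hexamethylenetetramine should attack C4, the position para to the free hydroxyl (both ortho positions carry methoxy groups, as in the formylation of 2,6-dimethoxyphenol to syringaldehyde), and hydride transfer followed by hydrolysis gives the aldehyde; no stereocentre.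

Step 3
Reactants: 10 4-hydroxy-2,3,5-trimethoxybenzaldehyde; 11 ethyl diazoacetate
Product: 12 ethyl 3-(4-hydroxy-2,3,5-trimethoxyphenyl)-3-oxopropanoate
Conditions: N2CHCO2Et (1.5 equiv), NbCl5 (10 mol%), CH2Cl2, 0 °C to rt
Reagents that add atoms: ethyl diazoacetate (11), CCOC(=O)C=[N+]=[N-]
Why: Roskamp reaction, in which the Lewis-acid-activated aldehyde adds the diazo carbon and the β-oxido diazonium ion loses N2 with a 1,2-hydride shift, so the β-ketoester should form in one step without protection of the phenol; no stereocentre.

Step 4
Reactants: 12 ethyl 3-(4-hydroxy-2,3,5-trimethoxyphenyl)-3-oxopropanoate; 13 phloroglucinol (benzene-1,3,5-triol, anhydrous)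
Product: 16 5,7,4'-trihydroxy-2',3',5'-trimethoxyflavone, via aroylketene 14 (not isolated), via diketone 15 (not isolated)
Conditions: phloroglucinol (2 equiv), neat melt (or Ph2O), 240 °C, Ar sweep to remove EtOH and H2O, 10–30 min
Reagents that add atoms: phloroglucinol (13), Oc1cc(O)cc(O)c1
Why: Heating aroylacetate 12 should expel ethanol through a six-membered transition state to give aroylketene 14, which acylates phloroglucinol at carbon and so forms the C4–C4a bond of diketone 15; O-acylation gives only an aryl β-ketoester that reverts to the ketene at this temperature, whereas the C-acyl product is held as a hydrogen-bonded 2-hydroxyaryl ketone. The closest known reaction type is the thermal, catalyst-free condensation of phenols with β-ketoesters to chromones (Mentzer pyrone synthesis), which is known for phloroglucinol and ethyl aroylacetates under solvent-free heating and gives 5,7-dihydroxyflavones. Ring C then closes by 6-exo-trig addition of a flanking hydroxyl of 15 to the B-ring ketone and loss of water, which forms O1–C2 and the C2=C3 double bond. No stereocentre is formed, and the target has none. The step needs chemoselectivity for the flavone over the isomeric 4-aryl-5,7-dihydroxycoumarin (Pechmann mode, attack of ring A on the ketone); the absence of acid and the low electrophilicity of a ketone that is a vinylogous acid through its para hydroxyl should secure this. It needs no regioselectivity, because the threefold symmetry of phloroglucinol makes its three ring carbons and, after acylation, the two flanking hydroxyls equivalent.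

**Compound list**
1 | 1,2,4-trimethoxybenzene | COc1ccc(OC)c(OC)c1 | starting material
2 | n-butyllithium | [Li]CCCC | starting material
3 | trimethyl borate | COB(OC)OC | starting material
4 | hydrogen peroxide | OO | starting material
5 | (2,3,6-trimethoxyphenyl)lithium (formed in the flask, not isolated) | [Li]c1c(OC)ccc(OC)c1OC | intermediate
6 | dimethyl (2,3,6-trimethoxyphenyl)boronate (formed in the flask, not isolated) | COB(OC)c1c(OC)ccc(OC)c1OC | intermediate
7 | 2,3,6-trimethoxyphenol | COc1ccc(OC)c(OC)c1O | intermediate
8 | hexamethylenetetramine | C1N2CN3CN1CN(C2)C3 | starting material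
9 | water | O | starting material
10 | 4-hydroxy-2,3,5-trimethoxybenzaldehyde | COc1cc(C=O)c(OC)c(OC)c1O | intermediate
11 | ethyl diazoacetate | CCOC(=O)C=[N+]=[N-] | starting material
12 | ethyl 3-(4-hydroxy-2,3,5-trimethoxyphenyl)-3-oxopropanoate | CCOC(=O)CC(=O)c1cc(OC)c(O)c(OC)c1OC | intermediate
13 | phloroglucinol (benzene-1,3,5-triol) | Oc1cc(O)cc(O)c1 | starting material
14 | aroylketene, 3-(4-hydroxy-2,3,5-trimethoxyphenyl)-3-oxoprop-1-en-1-one (formed in the flask, not isolated) | COc1cc(C(=O)C=C=O)c(OC)c(OC)c1O | intermediate
15 | 1-(4-hydroxy-2,3,5-trimethoxyphenyl)-3-(2,4,6-trihydroxyphenyl)propane-1,3-dione (formed in the flask, not isolated) | COc1cc(C(=O)CC(=O)c2c(O)cc(O)cc2O)c(OC)c(OC)c1O | intermediate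
16 | 5,7,4'-trihydroxy-2',3',5'-trimethoxyflavone (5,7-dihydroxy-2-(4-hydroxy-2,3,5-trimethoxyphenyl)-4H-chromen-4-one) | COc1cc(-c2cc(=O)c3c(O)cc(O)cc3o2)c(OC)c(OC)c1O | target

Total step count: 4. Longest linear sequence: 4 steps (1 → 7 → 10 → 12 → 16); phloroglucinol enters unprotected in the last step.

**Steps most likely to fail**

Step 4 (thermal annulation). The aroylketene may be used up by O-acylation, dimerisation or hydrolysis and decarboxylation faster than it acylates ring A at carbon, or ring closure may take the Pechmann course at the ketone. The fallback sets out from aldehyde 10 and comes back at target 16; it assembles ring C by enolate acylation of a ring-A ketone instead, so that the C2–C3 bond is made first. Methoxymethyl chloride and i-Pr2NEt in CH2Cl2 would give 4-(methoxymethoxy)-2,3,5-trimethoxybenzaldehyde F1. Pinnick oxidation (NaClO2, NaH2PO4, 2-methyl-2-butene, t-BuOH/H2O) would give 4-(methoxymethoxy)-2,3,5-trimethoxybenzoic acid F2. The neutral reagent 1-chloro-N,N,2-trimethylprop-1-en-1-amine would give 4-(methoxymethoxy)-2,3,5-trimethoxybenzoyl chloride F3. Commercial 2,4,6-trihydroxyacetophenone, polylithiated with LiN(SiMe3)2 (5 equiv, THF, −78 °C), would be acylated at its methyl carbon by F3 to 1-[4-(methoxymethoxy)-2,3,5-trimethoxyphenyl]-3-(2,4,6-trihydroxyphenyl)propane-1,3-dione F4. AcOH with catalytic H2SO4 at 95 °C should then cyclodehydrate F4 and remove the methoxymethyl group in the same operation, giving 16.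

Step 3 (Roskamp homologation). Aryl migration may compete with hydride migration in this electron-rich aldehyde, and the free phenol may tie up the Lewis acid so that the addition stalls. The fallback sets out from aldehyde 10 and comes back at β-ketoester 12. MeMgBr (3 equiv, THF) would give racemic 4-(1-hydroxyethyl)-2,3,6-trimethoxyphenol F5. DDQ in dioxane, which dehydrogenates para-hydroxybenzylic alcohols, would give 1-(4-hydroxy-2,3,5-trimethoxyphenyl)ethan-1-one F6. Claisen C-ethoxycarbonylation of the dianion of F6 (NaH, diethyl carbonate, THF, reflux) would give 12.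

Step 2 (Duff formylation). Attack may be slow or may lose regioselectivity between C4 and C5, and the electron-rich phenol may be oxidised in hot acid. The fallback sets out from phenol 7 and comes back at aldehyde 10. N-Bromosuccinimide in MeCN at 0 °C, para-selective for phenols, would give 4-bromo-2,3,6-trimethoxyphenol F7. Deprotonation with NaH, bromine–lithium exchange with t-BuLi (2.1 equiv, THF, −78 °C) and a DMF quench would give 10.

**Further compounds**
F1 | step 4 | 4-(methoxymethoxy)-2,3,5-trimethoxybenzaldehyde | COCOc1c(OC)cc(C=O)c(OC)c1OC
F2 | step 4 | 4-(methoxymethoxy)-2,3,5-trimethoxybenzoic acid | COCOc1c(OC)cc(C(=O)O)c(OC)c1OC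
F3 | step 4 | 4-(methoxymethoxy)-2,3,5-trimethoxybenzoyl chloride | COCOc1c(OC)cc(C(=O)Cl)c(OC)c1OC
F4 | step 4 | 1-[4-(methoxymethoxy)-2,3,5-trimethoxyphenyl]-3-(2,4,6-trihydroxyphenyl)propane-1,3-dione | COCOc1c(OC)cc(C(=O)CC(=O)c2c(O)cc(O)cc2O)c(OC)c1OC
F5 | step 3 | 4-(1-hydroxyethyl)-2,3,6-trimethoxyphenol (racemic) | COc1cc(C(C)O)c(OC)c(OC)c1O
F6 | step 3 | 1-(4-hydroxy-2,3,5-trimethoxyphenyl)ethan-1-one | COc1cc(C(C)=O)c(OC)c(OC)c1O
F7 | step 2 | 4-bromo-2,3,6-trimethoxyphenol | COc1cc(Br)c(OC)c(OC)c1O
A1 | direct plan | 4-(benzyloxy)-2,3,5-trimethoxybenzaldehyde | COc1cc(C=O)c(OC)c(OC)c1OCc1ccccc1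
A2 | direct plan | 1-[2,4-bis(benzyloxy)-6-hydroxyphenyl]ethan-1-one | CC(=O)c1c(O)cc(OCc2ccccc2)cc1OCc1ccccc1
A3 | direct plan | (E)-1-[2,4-bis(benzyloxy)-6-hydroxyphenyl]-3-[4-(benzyloxy)-2,3,5-trimethoxyphenyl]prop-2-en-1-one | COc1cc(/C=C/C(=O)c2c(O)cc(OCc3ccccc3)cc2OCc2ccccc2)c(OC)c(OC)c1OCc1ccccc1
A4 | direct plan | 5,7-bis(benzyloxy)-2-[4-(benzyloxy)-2,3,5-trimethoxyphenyl]-4H-chromen-4-one | COc1cc(-c2cc(=O)c3c(OCc4ccccc4)cc(OCc4ccccc4)cc3o2)c(OC)c(OC)c1OCc1ccccc1
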